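**Plan**

- Retrosynthesis: (1) the carbinol goes back to a pyrrolidin-3-one, which is cut at its C3–C4 bond (Dieckmann) and its N–CH2 bond (aza-Michael). (2) The cyclohexane is cut twice: between its CH(CO2Me) and the neighbouring ring CH2, and between the aminated quaternary carbon and its other ring CH2. (3) Then the N–CH2 bond of the aminoethyl arm, the indoline C2–CH2CO2Me bond, the indoline N=C2 bond and the C3–allyl bond.
- Enabling feature: the CH(CO2Me) of the cyclohexane is the α-carbon of an acetate on indoline C2. The ring CH2 beside it is the β-carbon of a hidden dehydroalanine, whose α-carbon is the aminated quaternary carbon shared by cyclohexane, azocine and pyrrolidine, whose amino group is the azocine nitrogen and whose carboxyl carbon is the carbinol carbon. An ester enolate adding to that acrylate leaves an α-amino ester enolate that closes the second two-carbon bridge on a chloroethyl arm.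
- Forward order of rings: temporary δ-lactone → indoline (3H-indole, then N-acyliminium Mannich) → azocine and cyclohexane in one operation → pyrrolidine.
- Stereochemistry: indoline C3 from an asymmetric allylation; indoline C2 from the cis-fused temporary lactone; the aminated bridgehead from the geometry of the bicycle; the CH(CO2Me) from kinetic protonation of the caged enolate; the carbinol from a CBS reduction.

Key step: step 10

Remark: the enantiomer of the chiral ligand that leads to the (3S) product in step 3 is assigned by a test reaction.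

**Route**

Step 1
Reactants: 1 methyl acetoacetate; 2 formaldehyde (monomer gas from cracked paraformaldehyde)
Product: 4 oxane-2,4-dione, via methyl 5-hydroxy-3-oxopentanoate 3 (not isolated)
Conditions: NaH, then n-BuLi, THF, 0 °C; CH2O (g), −20 °C; 1 M NaOH, rt; HCl to pH 1
Reagents that add atoms: formaldehyde 2 (C=O)
Why: The acetoacetate dianion should undergo aldol addition to formaldehyde at its terminal carbon, and saponification followed by acidification should close the δ-lactone (lactonization) that serves as the temporary ring.

Step 2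
Reactants: 4 oxane-2,4-dione; 5 1-fluoro-2-nitrobenzene
Product: 6 4-hydroxy-3-(2-nitrophenyl)-5,6-dihydro-2H-pyran-2-one
Conditions: K2CO3, DMSO, 80 °C; aq. HCl
Reagents that add atoms: 1-fluoro-2-nitrobenzene 5 (O=[N+]([O-])c1ccccc1F)
Why: The stabilized enolate of the 1,3-dicarbonyl unit should displace fluoride ortho to the nitro group by nucleophilic aromatic substitution (SNAr C-arylation), as cyclic 1,3-diones do.

Step 3
Reactants: 6 4-hydroxy-3-(2-nitrophenyl)-5,6-dihydro-2H-pyran-2-one; 7 allyl acetate
Product: 8 (3S)-3-(2-nitrophenyl)-3-(prop-2-en-1-yl)oxane-2,4-dione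
Conditions: Pd2(dba)3·CHCl3 (2.5 mol %), trans-N,N'-bis(2-diphenylphosphinobenzoyl)cyclohexane-1,2-diamine (7.5 mol %, the enantiomer that delivers (3S)-8), CH2Cl2, 0 °C
Reagents that add atoms: allyl acetate 7 (CC(=O)OCC=C)
Why: In this Tsuji–Trost asymmetric allylic alkylation the prochiral, unsymmetrical lactone–ketone enolate should attack the π-allylpalladium complex inside the chiral pocket of the ligand, which creates the quaternary stereocenter that becomes indoline C3.

Step 4
Reactants: 8 (3S)-3-(2-nitrophenyl)-3-(prop-2-en-1-yl)oxane-2,4-dione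
Product: 10 (9bS)-9b-(prop-2-en-1-yl)-3,4-dihydropyrano[4,3-b]indol-1(9bH)-one, via aminophenyl dione 9 (not isolated)
Conditions: Fe powder, AcOH, 70 °C
Reagents that add atoms: none
Why: Béchamp reduction of the nitro group should give the aniline, which condenses with the ketone faster than it acylates on the lactone (reductive cyclization to the 3H-indole), leaving the allyl group and the quaternary centre untouched.

Step 5
Reactants: 10 (9bS)-9b-(prop-2-en-1-yl)-3,4-dihydropyrano[4,3-b]indol-1(9bH)-one; 11 methyl chloroformate; 12 1-(tert-butyldimethylsilyloxy)-1-methoxyethene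
Product: 14 methyl (4aR,9bS)-4a-(2-methoxy-2-oxoethyl)-1-oxo-9b-(prop-2-en-1-yl)-1,3,4,9b-tetrahydropyrano[4,3-b]indole-5(4aH)-carboxylate, via N-methoxycarbonyl indoleninium chloride 13 (not isolated)
Conditions: ClCO2Me, CH2Cl2, −78 °C; then 12, TMSOTf (10 mol %), −78 → 0 °C
Reagents that add atoms: methyl chloroformate 11 (COC(=O)Cl); 1-(tert-butyldimethylsilyloxy)-1-methoxyethene 12 (C=C(OC)O[Si](C)(C)C(C)(C)C)
Why: N-acylation turns the imine into an N-acyliminium ion that the ketene silyl acetal should attack in a Mukaiyama–Mannich reaction from the face of the allyl group, the only trajectory that leaves the lactone cis-fused to the five-membered ring, so the acetate arm at the new quaternary C2 ends cis to the allyl group.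

Step 6
Reactants: 14 the Mannich lactone; 15 thionyl chloride; 16 methanol
Product: 18 dimethyl (2S,3S)-2-(2-chloroethyl)-2-(2-methoxy-2-oxoethyl)-3-(prop-2-en-1-yl)-2,3-dihydro-1H-indole-1,3-dicarboxylate, via chloroethyl acyl chloride 17 (not isolated)
Conditions: SOCl2, ZnCl2 (10 mol %), 60 °C; then MeOH, 0 °C → rt
Reagents that add atoms: thionyl chloride 15 (O=S(Cl)Cl); methanol 16 (CO)
Why: Lewis-acid-assisted attack of chloride at the O–CH2 carbon should open the lactone by alkyl–oxygen cleavage (ring-opening chlorination) to the acyl chloride, and methanolysis gives the methyl ester, so the temporary ring leaves behind the C3 ester and the chloroethyl arm without touching a stereocenter.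

Step 7
Reactants: 18 the allyl chloro diester; 19 ozone
Product: 21 dimethyl (2S,3S)-2-(2-chloroethyl)-2-(2-methoxy-2-oxoethyl)-3-(2-oxoethyl)-2,3-dihydro-1H-indole-1,3-dicarboxylate, via secondary ozonide 20 (not isolated)
Conditions: O3, CH2Cl2, −78 °C; Me2S, −78 °C → rt
Reagents that add atoms: ozone 19 ([O-][O+]=O)
Why: Ozonolysis with reductive work-up should cleave the only alkene to the aldehyde, while the acylated aniline ring is too electron-poor to compete at −78 °C.

Step 8
Reactants: 21 the aldehyde; 22 L-serine methyl ester hydrochloride; 23 di-tert-butyl dicarbonate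
Product: 25 dimethyl (2S,3S)-3-{2-[(tert-butoxycarbonyl)((2S)-3-hydroxy-1-methoxy-1-oxopropan-2-yl)amino]ethyl}-2-(2-chloroethyl)-2-(2-methoxy-2-oxoethyl)-2,3-dihydro-1H-indole-1,3-dicarboxylate, via secondary amine 24 (not isolated)
Conditions: 22, Et3N, CH2Cl2, rt; then Boc2O, NaBH(OAc)3, rt
Reagents that add atoms: L-serine methyl ester hydrochloride 22 (COC(=O)[C@@H](N)CO.Cl); di-tert-butyl dicarbonate 23 (CC(C)(C)OC(=O)OC(=O)OC(C)(C)C)
Why: Reductive amination through the iminium ion, with the secondary amine trapped as its Boc carbamate as it forms, should prevent γ-lactam formation on the C3 ester; the serine stereocenter is carried only until step 9.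

Step 9
Reactants: 25 the N-Boc serine derivative
Product: 27 dimethyl (2S,3S)-3-{2-[(tert-butoxycarbonyl)(3-methoxy-3-oxoprop-1-en-2-yl)amino]ethyl}-2-(2-chloroethyl)-2-(2-methoxy-2-oxoethyl)-2,3-dihydro-1H-indole-1,3-dicarboxylate, via serine mesylate 26 (not isolated)
Conditions: MsCl, Et3N, CH2Cl2, 0 °C; DBU, rt
Reagents that add atoms: none
Why: Mesylation and base-induced β-elimination (E1cB) should give the N-Boc N-alkyl dehydroalanine ester, the acrylate acceptor of the key step, and erase the serine stereocenter.

Step 10
Reactants: 27 the dehydroalanine chloro triester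
Product: 29 caged N-Boc amino triester (bicyclo[4.2.2] core: indoline, cyclohexane and azocine closed; Boc on the azocine nitrogen, CO2Me on the aminated bridgehead; configurations as in the target), via azocine potassium enolate 28 (not isolated)
Conditions: KN(SiMe3)2 (1.2 equiv), THF (0.005 M), −78 → 25 °C; KN(SiMe3)2 (1.5 equiv), −78 °C; AcOH, −78 °C
Reagents that add atoms: none
Why: KN(SiMe3)2 removes a proton from the only enolizable position, the CH2 of the C2 acetate; the potassium enolate adds to the CH2 terminus of the N-Boc dehydroalanine (8-endo-trig Michael addition, which forms the bond between the ester-bearing CH and the ring CH2 and closes the azocine), and the α-amino ester enolate left at the former alkene carbon displaces chloride from the 2-chloroethyl arm (6-exo-tet), which closes the cyclohexane and completes the bicyclo[4.2.2] core. The closest known reaction type is the Michael-initiated ring closure, that is, conjugate addition of an ester enolate to a dehydroamino ester followed by alkylation of the resulting amino ester enolate, here with both events intramolecular. The aminated quaternary carbon is a bridgehead whose configuration follows from the cis arrangement of the acetate and aminoethyl arms on the indoline (fixed in step 5), because the second bond can only form on the enolate face that lets all three bridges close. The CH(CO2Me) centre is set at the end: the second portion of base converts the caged ester into its enolate, and protonation at −78 °C should occur from the open face beside the unsubstituted CH2CH2 bridge, away from the azocine CH2 next to indoline C3, which leaves CO2Me syn to the nitrogen bridge as in the target. The step needs C-attack at the acrylate terminus to win over intermolecular addition and over loss of the carbamate nitrogen from the β-position of the first enolate; high dilution, enolate formation at low temperature and the proximity enforced by the cis arms should secure this, and the chloride stays inert toward the first enolate, for which only a 4-exo-tet closure is open.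

Step 11
Reactants: 29 the caged N-Boc amino triester
Product: 30 caged secondary amine (29 without Boc)
Conditions: TFA, CH2Cl2, 0 °C; aq. NaHCO3
Reagents that add atoms: none
Why: Acidolysis of the tert-butyl carbamate (Boc deprotection) should free the azocine nitrogen while the methyl carbamate and the three methyl esters survive, and the freed nitrogen sits next to a bridgehead where lactam formation would give a twisted amide.

Step 12
Reactants: 30 the caged secondary amine; 31 tert-butyl acrylate
Product: 32 caged tertiary amine carrying the N-CH2CH2CO2t-Bu arm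
Conditions: tert-butyl acrylate (5 equiv), MeOH, 60 °C
Reagents that add atoms: tert-butyl acrylate 31 (C=CC(=O)OC(C)(C)C)
Why: Aza-Michael addition of the secondary amine to the acrylate should install the two carbons of the pyrrolidine, with excess acceptor and a protic solvent offsetting the hindrance of the α-quaternary amine; no stereocenter is formed.

Step 13
Reactants: 32 the amino tetraester
Product: 33 caged pyrrolidine β-keto tert-butyl ester (enol form: 3-hydroxy-2,5-dihydropyrrole-4-carboxylate spiro-fused at the aminated bridgehead)
Conditions: KN(SiMe3)2 (3 equiv), THF, −78 → 0 °C; re-cool to −78 °C; AcOH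
Reagents that add atoms: none
Why: In this Dieckmann condensation the enolate of the tert-butyl ester should attack the methyl ester on the aminated bridgehead (5-exo-trig, the only small-ring option) to close the pyrrolidine, and because the excess base also enolizes the caged CH(CO2Me), the cold quench repeats the kinetic protonation of step 10 and keeps that centre in the target configuration.

Step 14
Reactants: 33 the β-keto tert-butyl ester
Product: 35 caged pyrrolidin-3-one, via keto acid 34 (not isolated)
Conditions: TFA, CH2Cl2, rt; then toluene, 60 °C; aq. NaHCO3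
Reagents that add atoms: none
Why: Acidolysis of the tert-butyl ester followed by decarboxylation of the β-keto acid should leave the ketone under conditions that do not touch the methyl esters, the methyl carbamate or the ester-bearing CH.

Step 15
Reactants: 35 the caged pyrrolidin-3-one
Product: 36 CNP0144467.2 (target)
Conditions: (S)-2-methyl-CBS-oxazaborolidine (0.5 equiv), catecholborane, toluene, −78 °C; MeOH, aq. NaHCO3
Reagents that add atoms: none
Why: The Corey–Bakshi–Shibata reduction distinguishes the quaternary side of the ketone from its CH2 side under reagent control and should give the (R)-carbinol, with OH cis to the cyclohexane CH2 that leads to the ester-bearing CH, where the nearly symmetric cage offers little substrate bias.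

**Compound list**

1 | methyl acetoacetate | CC(=O)CC(=O)OC | starting material
2 | formaldehyde (from cracked paraformaldehyde) | C=O | starting material
3 | methyl 5-hydroxy-3-oxopentanoate (not isolated) | COC(=O)CC(=O)CCO | intermediate
4 | oxane-2,4-dione | O=C1CCOC(=O)C1 | intermediate
5 | 1-fluoro-2-nitrobenzene | O=[N+]([O-])c1ccccc1F | starting material
6 | 4-hydroxy-3-(2-nitrophenyl)-5,6-dihydro-2H-pyran-2-one (enol form of the 3-aryl dione) | OC1=C(c2ccccc2[N+](=O)[O-])C(=O)OCC1 | intermediate
7 | allyl acetate | CC(=O)OCC=C | starting material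
8 | (3S)-3-(2-nitrophenyl)-3-(prop-2-en-1-yl)oxane-2,4-dione | C=CC[C@]1(c2ccccc2[N+](=O)[O-])C(=O)CCOC1=O | intermediate
9 | (3S)-3-(2-aminophenyl)-3-(prop-2-en-1-yl)oxane-2,4-dione (not isolated) | C=CC[C@]1(c2ccccc2N)C(=O)CCOC1=O | intermediate
10 | (9bS)-9b-(prop-2-en-1-yl)-3,4-dihydropyrano[4,3-b]indol-1(9bH)-one (3H-indole fused to the δ-lactone) | O=C1OCCC2=Nc3ccccc3[C@]12CC=C | intermediate
11 | methyl chloroformate | COC(=O)Cl | starting material
12 | 1-(tert-butyldimethylsilyloxy)-1-methoxyethene | C=C(OC)O[Si](C)(C)C(C)(C)C | starting material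
13 | (9bS)-5-(methoxycarbonyl)-1-oxo-9b-(prop-2-en-1-yl)-1,3,4,9b-tetrahydropyrano[4,3-b]indol-5-ium chloride (N-acyliminium salt, not isolated) | COC(=O)[N+]1=C2CCOC(=O)[C@@]2(CC=C)c2ccccc21.[Cl-] | intermediate
14 | methyl (4aR,9bS)-4a-(2-methoxy-2-oxoethyl)-1-oxo-9b-(prop-2-en-1-yl)-1,3,4,9b-tetrahydropyrano[4,3-b]indole-5(4aH)-carboxylate (lactone cis-fused, acetate arm cis to allyl) | COC(=O)C[C@]12CCOC(=O)[C@@]1(CC=C)c1ccccc1N2C(=O)OC | intermediate
15 | thionyl chloride | O=S(Cl)Cl | starting material
16 | methanol | CO | starting material
17 | methyl (2S,3S)-3-(chlorocarbonyl)-2-(2-chloroethyl)-2-(2-methoxy-2-oxoethyl)-3-(prop-2-en-1-yl)-2,3-dihydro-1H-indole-1-carboxylate (not isolated) | COC(=O)C[C@]1(CCCl)[C@@](CC=C)(C(=O)Cl)c2ccccc2N1C(=O)OC | intermediate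
18 | dimethyl (2S,3S)-2-(2-chloroethyl)-2-(2-methoxy-2-oxoethyl)-3-(prop-2-en-1-yl)-2,3-dihydro-1H-indole-1,3-dicarboxylate | COC(=O)C[C@]1(CCCl)[C@@](CC=C)(C(=O)OC)c2ccccc2N1C(=O)OC | intermediate
19 | ozone | [O-][O+]=O | starting material
20 | secondary ozonide of 18 (1,2,4-trioxolan-3-ylmethyl group on indoline C3; epimers at the trioxolane carbon; not isolated) | COC(=O)C[C@]1(CCCl)[C@@](CC2OCOO2)(C(=O)OC)c2ccccc2N1C(=O)OC | intermediate
21 | dimethyl (2S,3S)-2-(2-chloroethyl)-2-(2-methoxy-2-oxoethyl)-3-(2-oxoethyl)-2,3-dihydro-1H-indole-1,3-dicarboxylate | COC(=O)C[C@]1(CCCl)[C@@](CC=O)(C(=O)OC)c2ccccc2N1C(=O)OC | intermediate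
22 | L-serine methyl ester hydrochloride | COC(=O)[C@@H](N)CO.Cl | starting material
23 | di-tert-butyl dicarbonate | CC(C)(C)OC(=O)OC(=O)OC(C)(C)C | starting material
24 | N-[2-(indolin-3-yl)ethyl] L-serine methyl ester derived from 21 (secondary amine, not isolated) | COC(=O)C[C@]1(CCCl)[C@@](CCN[C@@H](CO)C(=O)OC)(C(=O)OC)c2ccccc2N1C(=O)OC | intermediate
25 | dimethyl (2S,3S)-3-{2-[(tert-butoxycarbonyl)((2S)-3-hydroxy-1-methoxy-1-oxopropan-2-yl)amino]ethyl}-2-(2-chloroethyl)-2-(2-methoxy-2-oxoethyl)-2,3-dihydro-1H-indole-1,3-dicarboxylate | COC(=O)C[C@]1(CCCl)[C@@](CCN(C(=O)OC(C)(C)C)[C@@H](CO)C(=O)OC)(C(=O)OC)c2ccccc2N1C(=O)OC | intermediate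
26 | O-methanesulfonate of 25 (not isolated) | COC(=O)C[C@]1(CCCl)[C@@](CCN(C(=O)OC(C)(C)C)[C@@H](COS(C)(=O)=O)C(=O)OC)(C(=O)OC)c2ccccc2N1C(=O)OC | intermediate
27 | dimethyl (2S,3S)-3-{2-[(tert-butoxycarbonyl)(3-methoxy-3-oxoprop-1-en-2-yl)amino]ethyl}-2-(2-chloroethyl)-2-(2-methoxy-2-oxoethyl)-2,3-dihydro-1H-indole-1,3-dicarboxylate | COC(=O)C[C@]1(CCCl)[C@@](CCN(C(=O)OC(C)(C)C)C(=C)C(=O)OC)(C(=O)OC)c2ccccc2N1C(=O)OC | intermediate
28 | potassium enolate of the azocine-fused Michael adduct (eight-membered ring closed, chloroethyl arm still free; ester-bearing CH undefined; not isolated) | COC(=O)C1CC(=C([O-])OC)N(C(=O)OC(C)(C)C)CC[C@]2(C(=O)OC)c3ccccc3N(C(=O)OC)[C@]12CCCl.[K+] | intermediate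
29 | caged N-Boc amino triester (target skeleton without the two pyrrolidine CH2 carbons; Boc on the azocine nitrogen, CO2Me on the aminated bridgehead; ester CH R, aminated bridgehead R, indoline C2 R, indoline C3 S) | COC(=O)[C@@H]1C[C@@]2(C(=O)OC)CC[C@@]13N(C(=O)OC)c1ccccc1[C@@]3(C(=O)OC)CCN2C(=O)OC(C)(C)C | intermediate
30 | caged secondary amine (29 without Boc) | COC(=O)[C@@H]1C[C@@]2(C(=O)OC)CC[C@@]13N(C(=O)OC)c1ccccc1[C@@]3(C(=O)OC)CCN2 | intermediate
31 | tert-butyl acrylate | C=CC(=O)OC(C)(C)C | starting material
32 | caged tertiary amine with the N-(3-tert-butoxy-3-oxopropyl) arm | COC(=O)[C@@H]1C[C@@]2(C(=O)OC)CC[C@@]13N(C(=O)OC)c1ccccc1[C@@]3(C(=O)OC)CCN2CCC(=O)OC(C)(C)C | intermediate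
33 | caged pyrrolidine β-keto tert-butyl ester, enol form | COC(=O)[C@@H]1C[C@@]23CC[C@@]14N(C(=O)OC)c1ccccc1[C@@]4(C(=O)OC)CCN2CC(C(=O)OC(C)(C)C)=C3O | intermediate
34 | caged pyrrolidin-3-one-4-carboxylic acid (carboxyl-bearing carbon undefined; not isolated) | COC(=O)[C@@H]1C[C@@]23CC[C@@]14N(C(=O)OC)c1ccccc1[C@@]4(C(=O)OC)CCN2CC(C(=O)O)C3=O | intermediate
35 | caged pyrrolidin-3-one (target with C=O in place of CH–OH) | COC(=O)[C@@H]1C[C@@]23CC[C@@]14N(C(=O)OC)c1ccccc1[C@@]4(C(=O)OC)CCN2CCC3=O | intermediate
36 | CNP0144467.2 | COC(=O)[C@@H]1C[C@@]23CC[C@@]14N(C(=O)OC)c1ccccc1[C@@]4(C(=O)OC)CCN2CC[C@H]3O | target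

**Step count and risks**

Total steps: 15. Longest linear sequence: 15 (fully linear from methyl acetoacetate).

Steps most likely to fail:

1. Step 10. The eight-membered Michael closure may lose to intermolecular conjugate addition, or the first enolate may expel the carbamate nitrogen from its β-position before it cyclizes. Fallback, from 18 back to 30: the potassium enolate of 18 (KN(SiMe3)2, THF, −78 °C) is added to methyl 2-[bis(tert-butoxycarbonyl)amino]acrylate (C=C(C(=O)OC)N(C(=O)OC(C)(C)C)C(=O)OC(C)(C)C). This intermolecular Michael addition has no ring to close, and the amino ester enolate then closes the cyclohexane on the chloroethyl arm to give the spiro[cyclohexane-1,2'-indoline] bis-Boc amino ester F1. Ozonolysis (O3; Me2S) gives the aldehyde F2. TFA then frees the primary amine, and NaBH(OAc)3 closes the azocine by intramolecular reductive amination to the caged secondary amine with undefined ester CH F3. Only the epimer of F1 with nitrogen on the side of the aldehyde arm can close. Enolization and cold protonation of F3 as in step 10 returns the route at 30.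

2. Step 5. Proton loss from the N-acyliminium ion to an ene-carbamate may outrun carbon–carbon bond formation at the hindered carbon. Fallback, from 10 back to 14: Reformatsky addition of BrZnCH2CO2Me (methyl bromoacetate, Zn, THF) to the C=N bond activated by BF3·OEt2 should give the N–H indoline acetate lactone F4, under the same cis-fusion control. N-acylation (NaN(SiMe3)2, ClCO2Me, THF, −78 °C) returns the route at 14.

3. Step 3. Enantioface discrimination on the aryl-substituted enolate may be poor, or O-allylation may compete. Fallback, from 6 back to 8: allylation with an achiral catalyst (Pd(PPh3)4, allyl acetate, THF) gives the racemic allyl dione F5, and separation of its enantiomers on a chiral stationary phase (preparative SFC) returns the route at 8.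

Further compounds
F1 | step 10 | spiro[cyclohexane-1,2'-indoline] amino ester with N(Boc)2 and CO2Me on the aminated carbon, allyl on indoline C3, ester CH undefined | COC(=O)C1C[C@@](N(C(=O)OC(C)(C)C)C(=O)OC(C)(C)C)(C(=O)OC)CC[C@@]12N(C(=O)OC)c1ccccc1[C@@]2(C(=O)OC)CC=C
F2 | step 10 | aldehyde from F1 (2-oxoethyl in place of allyl) | COC(=O)C1C[C@@](N(C(=O)OC(C)(C)C)C(=O)OC(C)(C)C)(C(=O)OC)CC[C@@]12N(C(=O)OC)c1ccccc1[C@@]2(C(=O)OC)CC=O
F3 | step 10 | caged secondary amine 30 with undefined ester CH | COC(=O)C1C[C@@]2(C(=O)OC)CC[C@@]13N(C(=O)OC)c1ccccc1[C@@]3(C(=O)OC)CCN2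
F4 | step 5 | methyl 2-[(4aR,9bS)-1-oxo-9b-(prop-2-en-1-yl)-1,3,4,9b-tetrahydropyrano[4,3-b]indol-4a(5H)-yl]acetate (N–H indoline) | COC(=O)C[C@]12CCOC(=O)[C@@]1(CC=C)c1ccccc1N2
F5 | step 3 | racemic 3-(2-nitrophenyl)-3-(prop-2-en-1-yl)oxane-2,4-dione | C=CCC1(c2ccccc2[N+](=O)[O-])C(=O)CCOC1=O
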